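## Structural features

The target is a linear, achiral heptamer: seven benzene rings A–G joined by six diaryl ether oxygens, carrying seventeen free hydroxyl groups and no stereocentre. Ring A is a 2,4,6-trihydroxyphenyl ether and ring G a 3,4,5-trihydroxyphenyl ether. Rings B, C, E and F are 1,4-dioxygenated with hydroxyls at C3 and C5. Ring D is pentaoxygenated, with its two ether oxygens on adjacent carbons (C1 to ring C, C6 to ring E), hydroxyls at C3–C5 and one CH. Each ether oxygen sits on a carbon flanked by two oxygenated carbons in one ring (A, B, C, D, E, F in turn) and on an unhindered carbon of the next ring. The free polyphenol is fragile: rings D and G are pyrogallol-like and autoxidise in base, and rings A, F and G remain strongly nucleophilic even as methyl ethers. The real difficulty is six hindered diaryl ethers between electron-rich rings with no activating group left in the target, plus the regiochemistry of ring D. The key step uses ring F: C1 (O to ring E) and C4 (O to ring G) are para, with C3 and C5 hydroxylated. These map onto C4 and the exocyclic carbon of a 2-pyrone, with the lactone carbonyl carbon and C6 becoming the two C–OH carbons, so both ethers of ring F can be made at non-aromatic carbon before one C–C bond closes the ring.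

## Logic of the disconnections

27 to 26: the seventeen O–H bonds are traced back to O–CH3 bonds. The free polyphenol cannot be carried through base, copper or peracid, whereas methyl ethers are uniform, small and already present in the catalogue building blocks. The demand is one reagent that cleaves seventeen aryl methyl ethers and leaves six diaryl ethers intact.

26 to 25 and 11: the bond between the ring D oxygen (on C6) and C1 of ring E is cut. This splits seven rings into four and three and uses the natural polarity of every link: a doubly ortho-substituted phenol oxygen attacks an unhindered aryl carbon. The forward step must join a hindered, electron-rich phenoxide to an unactivated, electron-rich aryl bromide. Direct copper catalysis is preferred to an aryl(2,4,6-trimethoxyphenyl)iodonium salt, because that salt would have to be formed in the presence of rings F and G, which are about as nucleophilic as the arene meant to become the dummy ligand.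

11 to 10 to 8: after the two O-methyl bonds of ring F, the ring F C–C bond between the carbon bearing the ring G ether and a neighbouring hydroxylated carbon is cut, with 9 as the open-chain relay. Ring F reverts to a 2-pyrone, so neither of its hindered ethers needs an aryl–oxygen coupling. The forward step must open the lactone, close through carbon rather than oxygen, and keep the vinylogous aryloxy group.

8 to 6 and 7, 6 to 4, 4 to 2 and 3, 2 to 1: the CH2–O bond, the C–Cl bond and the C4–O bond of the pyrone are cut in turn. Each is a substitution at sp3 or vinylogous acyl carbon, which tolerates hindered phenoxides. Functionalising the methyl group through its anion (5) avoids electrophilic halogenating agents that would attack ring E. A C4 bromide replaces a sulfonate so that the phenoxide of 3 has no sulfur centre to attack. The demand is mono-chlorination and substitution at CH2 faster than aryloxide exchange at C4.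

25 to 23 to 19 and 22, and 22 to 20: the ring D hydroxyl is traced to a formyl group (via 24), then the ring C oxygen to ring D carbon bond is cut. The formyl group activates the ortho bromide for coupling and is the latent hydroxyl, so no protecting group is needed. The ring D pattern is fixed without ambiguity because 20 has only one kind of free position (via 21). The demand is a coupling in which both partners are ortho-substituted.

19 to 17 to 16 and 13, and 16 to 14 to 12 and 13: the same two cuts are repeated for rings C and B (via 18 and 15). Here the bromide is para to the formyl group and unhindered, so these are the easiest couplings of the route. The demand is aryl migration to oxygen without oxidation of the electron-rich rings already present.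

## Other disconnections considered

Alternative 1: The cut removes the two ring B bonds on either side of the CH=C(O–ring A) unit. In the forward sense the cyclobutenone A2 is heated with the ethynyl ether A3; electrocyclic opening, (2+2) addition, a second opening and 6π closure would give phenol A1.
- In its favour: two C–C bonds form in one reagent-free thermal step, the regiochemistry follows from the polarity of the partners, and the reaction type is established for alkoxyalkynes. On that last count it is better placed than step 5, which has no precedent on its substrate class.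
- It equals the chosen plan in placing both ethers on the ring before aromatisation, and it has no leaving group that an external nucleophile could exchange.
- Against it here: A2 and A3 each need several steps and both are sensitive. A1 carries an ethoxy and a free hydroxyl that serve no purpose in a target where every oxygen ends as OH. Ring B is the ring that steps 7 and 8 deliver in two operations from catalogue materials.
- On step economy it is clearly worse, and it does nothing for ring D or the central union.

Alternative 2: The cut converts both diaryl ether bonds of the ABC trimer into ester links. In the forward sense zerovalent nickel from Ni(cod)2 with a chelating bis(dicyclohexylphosphino)thiophene would decarbonylate depside A5 twice to give trimer A4.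
- In its favour: esters of hindered phenols are trivial to make, the polarity matches the target exactly (hindered oxygen, unhindered carbon), and decarbonylative etherification is a known reaction type. These are real advantages over the three copper couplings of steps 7, 9 and 12 and over the unprecedented step 5.
- Step count to the stage of 19 (A4 is its benzyl ether) would be about equal.
- Against it here: the known scope favours activated aryl esters. A5 is an electron-rich benzoate of electron-rich, doubly ortho-substituted phenols, so both acyl–oxygen insertion and C–O reductive elimination would be slow. Two extrusions must succeed in one molecule at high temperature.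
- It addresses only the part of the target that the chosen plan already reaches with activated bromides, and does not help with ring D.

Alternative 3: The cut is the ring A C–C bond between the carbon bearing the ring B ether and a neighbouring C–OH. In the forward sense base would close dioxo ester A7 by attack of C6 on the ester to give triol A6.
- In its favour: it belongs to the same mechanistic family as step 5 (6-(enolexo)-exo-trig Claisen closure with an aromatic sink) but rests on closer precedent, since 3,5-dioxohexanoates are known to close to phloroglucinols. It has no vinylogous aryloxy group to lose. On both points it is the safer reaction.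
- It shares with step 5 the competition from closure through oxygen, here to pyrone A8.
- Against it here: it builds ring A, a terminal ring that is bought as 12, and forms only one ether of the ring where step 5 sets two. A6 would need trimethylation and debenzylation to reach 16, about five steps against two.

Key step: step 5

Assumption: 2,4,6-trimethoxyphenol (12), 4-bromo-2,6-dimethoxybenzaldehyde (13) and 5-bromo-1,2,3-trimethoxybenzene (20) are taken as catalogue chemicals.

## Route

Step 1
Reactants: 1 4-hydroxy-6-methyl-2H-pyran-2-one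
Product: 2 4-bromo-6-methyl-2H-pyran-2-one
Conditions: P2O5, n-Bu4NBr, toluene, 100 °C
Reagents that add atoms: tetrabutylammonium bromide, CCCC[N+](CCCC)(CCCC)CCCC.[Br-]
Why: Deoxybromination of a vinylogous acid: the enol oxygen is activated as a phosphate and displaced by bromide through addition–elimination at C4. The bromide is chosen because a phenoxide can attack it only at carbon.

Step 2
Reactants: 2 4-bromo-6-methyl-2H-pyran-2-one; 3 4-bromo-2,6-dimethoxyphenol
Product: 4 4-(4-bromo-2,6-dimethoxyphenoxy)-6-methyl-2H-pyran-2-one
Conditions: K2CO3, MeCN, 60 °C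
Reagents that add atoms: none
Why: Addition–elimination (vinylogous acyl substitution) at C4 of a 4-halo-2-pyrone. Attack at sp2 carbon from the open face of the ring is little affected by the two ortho-methoxy groups of the phenoxide, and addition at C2 or C6 is reversible.

Step 3
Reactants: 4 4-(4-bromo-2,6-dimethoxyphenoxy)-6-methyl-2H-pyran-2-one
Product: 6 4-(4-bromo-2,6-dimethoxyphenoxy)-6-(chloromethyl)-2H-pyran-2-one, via 6-(lithiomethyl)pyrone 5 (not isolated)
Conditions: LiN(SiMe3)2, THF, −78 °C; cannulated into C2Cl6, THF, −78 °C
Reagents that add atoms: hexachloroethane, ClC(Cl)(Cl)C(Cl)(Cl)Cl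
Why: Vinylogous deprotonation of the 6-methyl group of a 4-oxygenated 2-pyrone and electrophilic chlorination of the extended enolate at the exocyclic carbon. The amide base does not exchange the aryl bromide, and inverse addition into excess chlorine donor should limit proton transfer and dichlorination.

Step 4
Reactants: 6 4-(4-bromo-2,6-dimethoxyphenoxy)-6-(chloromethyl)-2H-pyran-2-one; 7 3,4,5-trimethoxyphenol
Product: 8 4-(4-bromo-2,6-dimethoxyphenoxy)-6-[(3,4,5-trimethoxyphenoxy)methyl]-2H-pyran-2-one
Conditions: K2CO3, NaI (cat.), acetone, rt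
Reagents that add atoms: none
Why: Williamson SN2 ether synthesis at an allylic-type primary chloride with iodide catalysis. At room temperature with one equivalent of phenol it should outrun aryloxide exchange at C4.

Step 5
Reactants: 8 4-(4-bromo-2,6-dimethoxyphenoxy)-6-[(3,4,5-trimethoxyphenoxy)methyl]-2H-pyran-2-one
Product: 10 5-(4-bromo-2,6-dimethoxyphenoxy)-2-(3,4,5-trimethoxyphenoxy)benzene-1,3-diol, via ring-opened methyl oxohexenoate 9 (not isolated)
Conditions: Mg(OMe)2, MeOH–THF, reflux, Ar; then 1 M HCl
Reagents that add atoms: none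
Why: Proposed new method: with magnesium bound to the lactone carbonyl, methoxide should add at C2 of 8 and open the ring to the chelated (2E)-enoate 9, in which the ester and the 5-oxo chain stay cis across C2=C3; reversible enolisation of the ketone towards C6, which the ring G aryloxy group makes more acidic, lets C6 attack the ester carbonyl, methoxide leaves, and the cyclohexenedione tautomerises to the resorcinol, held as its magnesium phenoxide until acidification. The closest known reaction type is the Mg(OMe)2-induced opening of 4-oxygenated 6-(2-oxoalkyl)-2-pyrones with Claisen reclosure to acylphloroglucinols and resorcinols; a pyrone bearing two aryloxy groups goes beyond it. Ring F closes in a 6-(enolexo)-exo-trig mode and no stereocentre is formed. Closure through carbon must beat return to the pyrone through oxygen; the latter is reversible, whereas aromatisation and magnesium chelation of the product are not. Reaction must go through the C6 enolate and not the more stable C4 dienolate; C4 could reach the ester only through a four-membered ring, so only C6 is productive. The ring E aryloxy group must survive methoxide; its two ortho-methoxy groups shield the vinylogous carbon, the opened chain is an anionic dienolate of low electrophilicity, and magnesium-bound methoxide is a weak nucleophile.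

Step 6
Reactants: 10 5-(4-bromo-2,6-dimethoxyphenoxy)-2-(3,4,5-trimethoxyphenoxy)benzene-1,3-diol
Product: 11 5-bromo-2-[3,5-dimethoxy-4-(3,4,5-trimethoxyphenoxy)phenoxy]-1,3-dimethoxybenzene
Conditions: MeI, K2CO3, DMF, rt
Reagents that add atoms: iodomethane, CI
Why: Williamson O-methylation of both resorcinol hydroxyls. It brings ring F to the same protecting group as all other rings and removes acidic protons before the copper coupling.

Step 7
Reactants: 12 2,4,6-trimethoxyphenol; 13 4-bromo-2,6-dimethoxybenzaldehyde
Product: 14 2,6-dimethoxy-4-(2,4,6-trimethoxyphenoxy)benzaldehyde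
Conditions: CuI (cat.), picolinic acid (cat.), K3PO4, DMSO, 90 °C, Ar
Reagents that add atoms: none
Why: Ullmann diaryl ether coupling with a picolinate-ligated monovalent copper catalyst, a combination suited to doubly ortho-substituted phenols. The bromide is unhindered and activated by the para formyl group.

Step 8
Reactants: 14 2,6-dimethoxy-4-(2,4,6-trimethoxyphenoxy)benzaldehyde
Product: 16 2,6-dimethoxy-4-(2,4,6-trimethoxyphenoxy)phenol, via aryl formate 15 (not isolated)
Conditions: mCPBA, CH2Cl2, 0 °C; then K2CO3 (cat.), MeOH, rt, Ar
Reagents that add atoms: 3-chloroperbenzoic acid, OOC(=O)c1cccc(Cl)c1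
Why: Baeyer–Villiger (Dakin-type) oxidation: the electron-rich aryl group flanked by two methoxy groups migrates to oxygen, and the formate is methanolysed. A reductive wash before methanolysis should remove excess peracid so the phenol is not oxidised further.

Step 9
Reactants: 16 2,6-dimethoxy-4-(2,4,6-trimethoxyphenoxy)phenol; 13 4-bromo-2,6-dimethoxybenzaldehyde
Product: 17 4-[2,6-dimethoxy-4-(2,4,6-trimethoxyphenoxy)phenoxy]-2,6-dimethoxybenzaldehyde
Conditions: CuI (cat.), picolinic acid (cat.), K3PO4, DMSO, 90 °C, Ar
Reagents that add atoms: none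
Why: Second Ullmann coupling of the same type as step 7. The new phenol has the same 2,6-dimethoxy environment and the same activated bromide is used.

Step 10
Reactants: 17 4-[2,6-dimethoxy-4-(2,4,6-trimethoxyphenoxy)phenoxy]-2,6-dimethoxybenzaldehyde
Product: 19 4-[2,6-dimethoxy-4-(2,4,6-trimethoxyphenoxy)phenoxy]-2,6-dimethoxyphenol, via aryl formate 18 (not isolated)
Conditions: mCPBA, CH2Cl2, 0 °C; then K2CO3 (cat.), MeOH, rt, Ar
Reagents that add atoms: 3-chloroperbenzoic acid, OOC(=O)c1cccc(Cl)c1
Why: Baeyer–Villiger oxidation and formate methanolysis as in step 8. The aldehyde again carries two ortho-methoxy groups, which favour aryl migration.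

Step 11
Reactants: 20 5-bromo-1,2,3-trimethoxybenzene
Product: 22 6-bromo-2,3,4-trimethoxybenzaldehyde, via aryl(chloro)methyl methyl ether 21 (not isolated)
Conditions: Cl2CHOMe, TiCl4, CH2Cl2, 0 °C; then H2O
Reagents that add atoms: dichloromethyl methyl ether, COC(Cl)Cl; water, O
Why: Rieche formylation. The two free positions of 20 are equivalent by symmetry and each is ortho and para to a methoxy group, so only one aldehyde can form, with bromine ortho to the formyl group.

Step 12
Reactants: 19 4-[2,6-dimethoxy-4-(2,4,6-trimethoxyphenoxy)phenoxy]-2,6-dimethoxyphenol; 22 6-bromo-2,3,4-trimethoxybenzaldehyde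
Product: 23 6-{4-[2,6-dimethoxy-4-(2,4,6-trimethoxyphenoxy)phenoxy]-2,6-dimethoxyphenoxy}-2,3,4-trimethoxybenzaldehyde
Conditions: CuI (cat.), picolinic acid (cat.), K3PO4, DMSO, 100 °C, Ar
Reagents that add atoms: none
Why: Ullmann coupling of a hindered phenol with an ortho-formyl aryl bromide. The ortho carbonyl group accelerates copper-mediated substitution, and the other ortho position of the bromide is a CH.

Step 13
Reactants: 23 6-{4-[2,6-dimethoxy-4-(2,4,6-trimethoxyphenoxy)phenoxy]-2,6-dimethoxyphenoxy}-2,3,4-trimethoxybenzaldehyde
Product: 25 6-{4-[2,6-dimethoxy-4-(2,4,6-trimethoxyphenoxy)phenoxy]-2,6-dimethoxyphenoxy}-2,3,4-trimethoxyphenol, via aryl formate 24 (not isolated)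
Conditions: mCPBA, CH2Cl2, 0 °C; then K2CO3 (cat.), MeOH, rt, Ar
Reagents that add atoms: 3-chloroperbenzoic acid, OOC(=O)c1cccc(Cl)c1
Why: Baeyer–Villiger oxidation and methanolysis turn the formyl group into the ring D hydroxyl, next to the ring C ether and a methoxy group. This is exactly the oxygen that must carry ring E.

Step 14
Reactants: 25 6-{4-[2,6-dimethoxy-4-(2,4,6-trimethoxyphenoxy)phenoxy]-2,6-dimethoxyphenoxy}-2,3,4-trimethoxyphenol; 11 5-bromo-2-[3,5-dimethoxy-4-(3,4,5-trimethoxyphenoxy)phenoxy]-1,3-dimethoxybenzene
Product: 26 heptadeca-O-methyl ether of the target (rings A–G joined as in 27, every hydroxyl as OMe)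
Conditions: CuI (cat.), picolinic acid (cat.), K3PO4, DMSO, 110 °C, Ar
Reagents that add atoms: none
Why: Ullmann coupling of the hindered ring D phenoxide with the unhindered ring E bromide, the same polarity as steps 7, 9 and 12. The bromide is electron-rich and would be used in excess at the higher temperature.

Step 15
Reactants: 26 heptadeca-O-methyl ether of the target
Product: 27 CNP0304148.0 (target heptamer with seventeen free hydroxyls)
Conditions: BBr3 (excess), CH2Cl2, −78 °C → rt; then H2O, 0 °C, Ar
Reagents that add atoms: none
Why: Lewis-acid cleavage of aryl methyl ethers by bromide attack on the boron-activated methyl group. Diaryl ethers have no alkyl carbon to attack and should survive, and the acidic work-up under argon protects the pyrogallol rings.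

## Compound list

1 | 4-hydroxy-6-methyl-2H-pyran-2-one | CC1=CC(O)=CC(=O)O1 | starting material
2 | 4-bromo-6-methyl-2H-pyran-2-one | CC1=CC(Br)=CC(=O)O1 | intermediate
3 | 4-bromo-2,6-dimethoxyphenol | COc1cc(Br)cc(OC)c1O | starting material
4 | 4-(4-bromo-2,6-dimethoxyphenoxy)-6-methyl-2H-pyran-2-one | CC1=CC(Oc2c(OC)cc(Br)cc2OC)=CC(=O)O1 | intermediate
5 | 4-(4-bromo-2,6-dimethoxyphenoxy)-6-(lithiomethyl)-2H-pyran-2-one (lithium dienolate of 4) | [Li]CC1=CC(Oc2c(OC)cc(Br)cc2OC)=CC(=O)O1 | intermediate
6 | 4-(4-bromo-2,6-dimethoxyphenoxy)-6-(chloromethyl)-2H-pyran-2-one | ClCC1=CC(Oc2c(OC)cc(Br)cc2OC)=CC(=O)O1 | intermediate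
7 | 3,4,5-trimethoxyphenol | COc1cc(O)cc(OC)c1OC | starting material
8 | 4-(4-bromo-2,6-dimethoxyphenoxy)-6-[(3,4,5-trimethoxyphenoxy)methyl]-2H-pyran-2-one | O=C1C=C(Oc2c(OC)cc(Br)cc2OC)C=C(COc2cc(OC)c(OC)c(OC)c2)O1 | intermediate
9 | methyl (2E)-3-(4-bromo-2,6-dimethoxyphenoxy)-5-oxo-6-(3,4,5-trimethoxyphenoxy)hex-2-enoate, present as its magnesium chelate | COC(=O)/C=C(/Oc1c(OC)cc(Br)cc1OC)CC(=O)COc1cc(OC)c(OC)c(OC)c1 | intermediate
10 | 5-(4-bromo-2,6-dimethoxyphenoxy)-2-(3,4,5-trimethoxyphenoxy)benzene-1,3-diol | Oc1cc(Oc2c(OC)cc(Br)cc2OC)cc(O)c1Oc1cc(OC)c(OC)c(OC)c1 | intermediate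
11 | 5-bromo-2-[3,5-dimethoxy-4-(3,4,5-trimethoxyphenoxy)phenoxy]-1,3-dimethoxybenzene (EFG bromide) | COc1cc(Oc2c(OC)cc(Br)cc2OC)cc(OC)c1Oc1cc(OC)c(OC)c(OC)c1 | intermediate
12 | 2,4,6-trimethoxyphenol | COc1cc(OC)c(O)c(OC)c1 | starting material
13 | 4-bromo-2,6-dimethoxybenzaldehyde | COc1cc(Br)cc(OC)c1C=O | starting material
14 | 2,6-dimethoxy-4-(2,4,6-trimethoxyphenoxy)benzaldehyde | COc1cc(OC)c(Oc2cc(OC)c(C=O)c(OC)c2)c(OC)c1 | intermediate
15 | 2,6-dimethoxy-4-(2,4,6-trimethoxyphenoxy)phenyl formate | COc1cc(OC)c(Oc2cc(OC)c(OC=O)c(OC)c2)c(OC)c1 | intermediate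
16 | 2,6-dimethoxy-4-(2,4,6-trimethoxyphenoxy)phenol | COc1cc(OC)c(Oc2cc(OC)c(O)c(OC)c2)c(OC)c1 | intermediate
17 | 4-[2,6-dimethoxy-4-(2,4,6-trimethoxyphenoxy)phenoxy]-2,6-dimethoxybenzaldehyde | COc1cc(OC)c(Oc2cc(OC)c(Oc3cc(OC)c(C=O)c(OC)c3)c(OC)c2)c(OC)c1 | intermediate
18 | 4-[2,6-dimethoxy-4-(2,4,6-trimethoxyphenoxy)phenoxy]-2,6-dimethoxyphenyl formate | COc1cc(OC)c(Oc2cc(OC)c(Oc3cc(OC)c(OC=O)c(OC)c3)c(OC)c2)c(OC)c1 | intermediate
19 | 4-[2,6-dimethoxy-4-(2,4,6-trimethoxyphenoxy)phenoxy]-2,6-dimethoxyphenol | COc1cc(OC)c(Oc2cc(OC)c(Oc3cc(OC)c(O)c(OC)c3)c(OC)c2)c(OC)c1 | intermediate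
20 | 5-bromo-1,2,3-trimethoxybenzene | COc1cc(Br)cc(OC)c1OC | starting material
21 | 1-bromo-2-[chloro(methoxy)methyl]-3,4,5-trimethoxybenzene (racemic, transient) | COc1cc(Br)c(C(Cl)OC)c(OC)c1OC | intermediate
22 | 6-bromo-2,3,4-trimethoxybenzaldehyde | COc1cc(Br)c(C=O)c(OC)c1OC | intermediate
23 | 6-{4-[2,6-dimethoxy-4-(2,4,6-trimethoxyphenoxy)phenoxy]-2,6-dimethoxyphenoxy}-2,3,4-trimethoxybenzaldehyde | COc1cc(OC)c(Oc2cc(OC)c(Oc3cc(OC)c(Oc4cc(OC)c(OC)c(OC)c4C=O)c(OC)c3)c(OC)c2)c(OC)c1 | intermediate
24 | 6-{4-[2,6-dimethoxy-4-(2,4,6-trimethoxyphenoxy)phenoxy]-2,6-dimethoxyphenoxy}-2,3,4-trimethoxyphenyl formate | COc1cc(OC)c(Oc2cc(OC)c(Oc3cc(OC)c(Oc4cc(OC)c(OC)c(OC)c4OC=O)c(OC)c3)c(OC)c2)c(OC)c1 | intermediate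
25 | 6-{4-[2,6-dimethoxy-4-(2,4,6-trimethoxyphenoxy)phenoxy]-2,6-dimethoxyphenoxy}-2,3,4-trimethoxyphenol (ABCD phenol) | COc1cc(OC)c(Oc2cc(OC)c(Oc3cc(OC)c(Oc4cc(OC)c(OC)c(OC)c4O)c(OC)c3)c(OC)c2)c(OC)c1 | intermediate
26 | heptadeca-O-methyl ether of the target: rings A–G joined as in 27, every hydroxyl as OMe | COc1cc(OC)c(Oc2cc(OC)c(Oc3cc(OC)c(Oc4cc(OC)c(OC)c(OC)c4Oc4cc(OC)c(Oc5cc(OC)c(Oc6cc(OC)c(OC)c(OC)c6)c(OC)c5)c(OC)c4)c(OC)c3)c(OC)c2)c(OC)c1 | intermediate
27 | CNP0304148.0: 2,4,6-trihydroxyphenyl ether (A), two 3,5-dihydroxy-1,4-phenylenedioxy rings (B, C), 3,4,5-trihydroxy-1,2-phenylenedioxy ring (D), two 3,5-dihydroxy-1,4-phenylenedioxy rings (E, F), 3,4,5-trihydroxyphenyl ether (G) | Oc1cc(O)c(Oc2cc(O)c(Oc3cc(O)c(Oc4cc(O)c(O)c(O)c4Oc4cc(O)c(Oc5cc(O)c(Oc6cc(O)c(O)c(O)c6)c(O)c5)c(O)c4)c(O)c3)c(O)c2)c(O)c1 | target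

## Step count and least certain steps

Total step count: 15. Longest linear sequence: 8 steps (steps 7, 8, 9, 10, 12, 13, 14 and 15 from 12; the branch from 1 through steps 1–6, 14 and 15 is equally long).

Step 5 (key step, proposed new method). The most likely failures are exchange of the vinylogous ring E aryloxy group by methoxide, before or after ring opening, and simple return of the opened chain to the pyrone without C-acylation. Both would drain material before the irreversible aromatisation. Fallback by known chemistry, setting out from 3 and 13 and coming back at 11: copper-catalysed Ullmann coupling of 3 with 13, in which the formyl-activated bromide of 13 should react ahead of the electron-rich bromide of 3, would give 4-(4-bromo-2,6-dimethoxyphenoxy)-2,6-dimethoxybenzaldehyde F1. Baeyer–Villiger oxidation would give 4-(4-bromo-2,6-dimethoxyphenoxy)-2,6-dimethoxyphenyl formate F2 and methanolysis 4-(4-bromo-2,6-dimethoxyphenoxy)-2,6-dimethoxyphenol F3. A second Ullmann coupling with 5-iodo-1,2,3-trimethoxybenzene at 80 °C, where the iodide reacts ahead of the bromide, would give 11.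

Step 3. Proton transfer between 5 and the more acidic product 6 during the quench would lead to over-chlorination and recovered 4. Fallback, setting out from 4 and coming back at 8: Riley oxidation of the methyl group with SeO2 in dioxane would give 4-(4-bromo-2,6-dimethoxyphenoxy)-2-oxo-2H-pyran-6-carbaldehyde F4, and NaBH4 reduction at 0 °C would give 4-(4-bromo-2,6-dimethoxyphenoxy)-6-(hydroxymethyl)-2H-pyran-2-one F5. Mitsunobu etherification with 7 (PPh3, diisopropyl azodicarboxylate, THF) would give 8, so no carbanion and no halide are involved.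

Step 14. Oxidative addition of the electron-rich bromide may be slow next to a bulky phenoxide, so reduction of the bromide and decomposition of the phenoxide at 110 °C could compete. Fallback, setting out from 11 and coming back at 26: copper-catalysed aromatic Finkelstein exchange (CuI, NaI, N,N'-dimethylethylenediamine, dioxane, 110 °C) would give 5-iodo-2-[3,5-dimethoxy-4-(3,4,5-trimethoxyphenoxy)phenoxy]-1,3-dimethoxybenzene F6. Oxidation to trivalent iodine (mCPBA, TsOH·H2O, MeCN) followed by excess 1,3,5-trimethoxybenzene would give {3,5-dimethoxy-4-[3,5-dimethoxy-4-(3,4,5-trimethoxyphenoxy)phenoxy]phenyl}(2,4,6-trimethoxyphenyl)iodonium tosylate F7. Metal-free arylation of 25 (KOt-Bu, THF, 40 °C) with selective transfer of the less electron-rich aryl group would give 26. The weak point of this fallback is attack of rings F and G on the trivalent iodine centre in competition with the added arene.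

Step 15. Incomplete cleavage of some of the seventeen hindered methyl ethers and oxidative loss of the free polyphenol during purification are the main dangers. Fallback, setting out from 26 and coming back at 27: after the same demethylation the crude product is acetylated without purification (Ac2O, pyridine) to the heptadecaacetate F8, which is stable to air and chromatography and can be separated from partly methylated material. Acid methanolysis (HCl, MeOH, Ar) then releases 27 without exposure to base.

Step 8 (the same concern applies to steps 10 and 13). Peracid may hydroxylate ring A or oxidise the product phenol to a quinone with loss of the aryloxy group. Fallback, setting out from 3 and 12 and coming back at 16: benzylation of 3 (BnBr, K2CO3) would give 2-(benzyloxy)-5-bromo-1,3-dimethoxybenzene F9. Ullmann coupling with 12 would give 2-[4-(benzyloxy)-3,5-dimethoxyphenoxy]-1,3,5-trimethoxybenzene F10, and hydrogenolysis (H2, Pd/C, EtOAc) would give 16 with no oxidant in the sequence.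

## Further compounds

F1 | step 5 | 4-(4-bromo-2,6-dimethoxyphenoxy)-2,6-dimethoxybenzaldehyde | COc1cc(Oc2c(OC)cc(Br)cc2OC)cc(OC)c1C=O
F2 | step 5 | 4-(4-bromo-2,6-dimethoxyphenoxy)-2,6-dimethoxyphenyl formate | COc1cc(Oc2c(OC)cc(Br)cc2OC)cc(OC)c1OC=O
F3 | step 5 | 4-(4-bromo-2,6-dimethoxyphenoxy)-2,6-dimethoxyphenol | COc1cc(Oc2c(OC)cc(Br)cc2OC)cc(OC)c1O
F4 | step 3 | 4-(4-bromo-2,6-dimethoxyphenoxy)-2-oxo-2H-pyran-6-carbaldehyde | O=CC1=CC(Oc2c(OC)cc(Br)cc2OC)=CC(=O)O1
F5 | step 3 | 4-(4-bromo-2,6-dimethoxyphenoxy)-6-(hydroxymethyl)-2H-pyran-2-one | OCC1=CC(Oc2c(OC)cc(Br)cc2OC)=CC(=O)O1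
F6 | step 14 | 5-iodo-2-[3,5-dimethoxy-4-(3,4,5-trimethoxyphenoxy)phenoxy]-1,3-dimethoxybenzene | COc1cc(Oc2c(OC)cc(I)cc2OC)cc(OC)c1Oc1cc(OC)c(OC)c(OC)c1
F7 | step 14 | {3,5-dimethoxy-4-[3,5-dimethoxy-4-(3,4,5-trimethoxyphenoxy)phenoxy]phenyl}(2,4,6-trimethoxyphenyl)iodonium tosylate | COc1cc(OC)c([I+]c2cc(OC)c(Oc3cc(OC)c(Oc4cc(OC)c(OC)c(OC)c4)c(OC)c3)c(OC)c2)c(OC)c1.Cc1ccc(cc1)S(=O)(=O)[O-]
F8 | step 15 | heptadecaacetate of 27 (every hydroxyl as OAc) | CC(=O)Oc1cc(OC(C)=O)c(Oc2cc(OC(C)=O)c(Oc3cc(OC(C)=O)c(Oc4cc(OC(C)=O)c(OC(C)=O)c(OC(C)=O)c4Oc4cc(OC(C)=O)c(Oc5cc(OC(C)=O)c(Oc6cc(OC(C)=O)c(OC(C)=O)c(OC(C)=O)c6)c(OC(C)=O)c5)c(OC(C)=O)c4)c(OC(C)=O)c3)c(OC(C)=O)c2)c(OC(C)=O)c1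
F9 | step 8 | 2-(benzyloxy)-5-bromo-1,3-dimethoxybenzene | COc1cc(Br)cc(OC)c1OCc1ccccc1
F10 | step 8 | 2-[4-(benzyloxy)-3,5-dimethoxyphenoxy]-1,3,5-trimethoxybenzene | COc1cc(OC)c(Oc2cc(OC)c(OCc3ccccc3)c(OC)c2)c(OC)c1
A1 | alternative 1 | 2-[4-(benzyloxy)-3,5-dimethoxyphenoxy]-3-ethoxy-5-(2,4,6-trimethoxyphenoxy)phenol | CCOc1cc(Oc2c(OC)cc(OC)cc2OC)cc(O)c1Oc1cc(OC)c(OCc2ccccc2)c(OC)c1
A2 | alternative 1 | 4-[4-(benzyloxy)-3,5-dimethoxyphenoxy]-3-ethoxycyclobut-2-en-1-one (racemic) | CCOC1=CC(=O)C1Oc1cc(OC)c(OCc2ccccc2)c(OC)c1
A3 | alternative 1 | 2-(ethynyloxy)-1,3,5-trimethoxybenzene | C#COc1c(OC)cc(OC)cc1OC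
A4 | alternative 2 | 2-{4-[4-(benzyloxy)-3,5-dimethoxyphenoxy]-2,6-dimethoxyphenoxy}-1,3,5-trimethoxybenzene | COc1cc(OC)c(Oc2cc(OC)c(Oc3cc(OC)c(OCc4ccccc4)c(OC)c3)c(OC)c2)c(OC)c1
A5 | alternative 2 | 2,4,6-trimethoxyphenyl 4-{[4-(benzyloxy)-3,5-dimethoxybenzoyl]oxy}-3,5-dimethoxybenzoate | COc1cc(OC)c(OC(=O)c2cc(OC)c(OC(=O)c3cc(OC)c(OCc4ccccc4)c(OC)c3)c(OC)c2)c(OC)c1
A6 | alternative 3 | 2-[4-(benzyloxy)-3,5-dimethoxyphenoxy]benzene-1,3,5-triol | Oc1cc(O)c(Oc2cc(OC)c(OCc3ccccc3)c(OC)c2)c(O)c1
A7 | alternative 3 | methyl 6-[4-(benzyloxy)-3,5-dimethoxyphenoxy]-3,5-dioxohexanoate | COC(=O)CC(=O)CC(=O)COc1cc(OC)c(OCc2ccccc2)c(OC)c1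
A8 | alternative 3 | 6-{[4-(benzyloxy)-3,5-dimethoxyphenoxy]methyl}-4-hydroxy-2H-pyran-2-one | O=C1C=C(O)C=C(COc2cc(OC)c(OCc3ccccc3)c(OC)c2)O1
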